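**Assumptions.** The target is taken exactly as drawn. Daucane numbering is used (C1 = quaternary C‑Me, C4 = C(OH)iPr, C5 = ring‑fusion CH, C6 = ester carbon, C8/C9 = epoxide). β is the face of C1‑Me and 4‑OH; α is the face of H‑5, 6‑O and the epoxide O. (S)‑(+)‑Terpinen‑4‑ol is assumed to be bought as the single enantiomer. All steps are proposed, not run; the cyclisation in Step 7 is new chemistry.

## Retrosynthetic overview

1. Target ⇒ acylation of 6‑OH and 6‑OH‑directed epoxidation of diol 10.
2. 10 ⇒ 4‑OH‑directed reduction of the trans‑fused hydroxy‑ketone 9.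
3. 9 ⇒ light‑driven radical "ene" cycloisomerisation of dienone 8. This forms C1–C10, the quaternary centre, the seven‑membered ring (second ring) and the C8=C9 alkene.
4. 8 ⇒ Grignard addition/oxidation on cyclopentene carbaldehyde 4.
5. 4 ⇒ ozonolysis/aldol ring contraction of (S)‑terpinen‑4‑ol (five‑membered ring first; C4 is bought, all other stereocentres are relayed from it).

## Route

**Step 1**
Reactants: 1, (S)‑(+)‑terpinen‑4‑ol
Product: 2, triethyl{[(1S)‑4‑methyl‑1‑(propan‑2‑yl)cyclohex‑3‑en‑1‑yl]oxy}silane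
Conditions: TESOTf, 2,6‑lutidine, CH2Cl2, 0 °C
Reagents that add atoms: triethylsilyl triflate, CC[Si](CC)(CC)OS(=O)(=O)C(F)(F)F
Why: Silylation of the tertiary alcohol with a silyl triflate masks the OH, so it cannot undergo β‑elimination or retro‑aldol in Steps 2–3; the stereocentre is untouched.

**Step 2**
Reactants: 2
Product: 3, (3S)‑6‑oxo‑3‑(propan‑2‑yl)‑3‑[(triethylsilyl)oxy]heptanal
Conditions: O3, CH2Cl2, −78 °C; then PPh3, −78 °C → rt
Reagents that add atoms: ozone, [O-][O+]=O
Why: Ozonolysis (Criegee) of the only alkene gives the methyl ketone and aldehyde termini without touching the silyl ether or the quaternary carbinol.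

**Step 3**
Reactants: 3
Product: 4, (5R)‑2‑methyl‑5‑(propan‑2‑yl)‑5‑[(triethylsilyl)oxy]cyclopent‑1‑ene‑1‑carbaldehyde
Conditions: piperidine (0.3 equiv), AcOH (0.3 equiv), benzene, 4 Å MS, 70 °C
Reagents that add atoms: none
Why: Enamine‑mediated intramolecular aldol condensation (5‑enolexo, aldehyde enamine onto the methyl ketone) gives the tetrasubstituted enal; with O4 silylated, only the new tertiary OH is lost.

**Step 4**
Reactants: 5, 2‑methylbut‑3‑en‑1‑ol (racemic)
Product: 6, 4‑bromo‑3‑methylbut‑1‑ene (racemic)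
Conditions: CBr4, PPh3, CH2Cl2, 0 °C
Reagents that add atoms: carbon tetrabromide, BrC(Br)(Br)Br
Why: Appel bromination of a primary alcohol; the racemic centre is erased in Step 7.

**Step 5**
Reactants: 4; 6 (as its Grignard reagent)
Product: 7, 1‑[(5R)‑5‑hydroxy‑2‑methyl‑5‑(propan‑2‑yl)cyclopent‑1‑en‑1‑yl]‑3‑methylpent‑4‑en‑1‑ol (mixture at the two side‑chain centres)
Conditions: 6, Mg, THF; add 4, −78 → 0 °C; aq NH4Cl; crude + TBAF, THF, rt
Reagents that add atoms: (2‑methylbut‑3‑en‑1‑yl)magnesium bromide from 6, C=CC(C)C[Mg]Br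
Why: Grignard 1,2‑addition to the enal installs C7–C10 (the primary homoallyl Grignard is the stable isomer), and fluoride removes the TES group; both new centres are destroyed later.

**Step 6**
Reactants: 7
Product: 8, 1‑[(5R)‑5‑hydroxy‑2‑methyl‑5‑(propan‑2‑yl)cyclopent‑1‑en‑1‑yl]‑3‑methylpent‑4‑en‑1‑one (both C3 epimers)
Conditions: Dess–Martin periodinane, NaHCO3, CH2Cl2, 0 °C → rt
Reagents that add atoms: none
Why: Dess–Martin oxidation takes the secondary allylic alcohol to the enone and leaves the tertiary alcohol; the γ,δ‑alkene cannot move into conjugation under buffered conditions.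

**Step 7**
Reactants: 8
Product: 9, (3R,3aR,8aR)‑3‑hydroxy‑6,8a‑dimethyl‑3‑(propan‑2‑yl)‑2,3,3a,5,8,8a‑hexahydroazulen‑4(1H)‑one (4β‑hydroxy‑5α‑H‑dauc‑8‑en‑6‑one, trans‑fused)
Conditions: (nBu4N)4[W10O32] (5 mol %), MeCN (0.01 M), 390 nm LEDs, 40 °C, Ar
Reagents that add atoms: none
Why: Proposed new method: excited decatungstate abstracts the weak, hydridic tertiary allylic C8–H (the α‑keto C7–H is polarity‑mismatched); the allyl radical attacks the enone β‑carbon C1 through its CH2 terminus (7‑endo Giese, shifting the alkene to C8=C9), and the α‑keto radical at C5 takes H back from reduced decatungstate, a redox‑neutral net Alder‑ene. The O4–H···O=C6 hydrogen bond should tilt the tether to the face anti to OH so C10 adds α (Me stays β), and H should reach C5 from the α face because the β face is flanked by C1‑Me and C4‑OH (trans fusion). Closest known chemistry: intermolecular decatungstate allylic C–H alkylation with electron‑poor alkenes, and radical 7‑endo Giese cyclisations.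

**Step 8**
Reactants: 9
Product: 10, (3R,3aS,4S,8aR)‑6,8a‑dimethyl‑3‑(propan‑2‑yl)‑1,2,3,3a,4,5,8,8a‑octahydroazulene‑3,4‑diol
Conditions: Me4NBH(OAc)3, MeCN/AcOH (1:1), −30 → 0 °C
Reagents that add atoms: none
Why: Saksena–Evans reduction: the borohydride bound to the 4β‑OH delivers hydride intramolecularly to the β face of C6, giving the 6α‑alcohol; external hydride would approach from the α face, away from the C1‑Me, and give the wrong epimer.

**Step 9**
Reactants: 10
Product: 11, 8α,9α‑epoxy diol
Conditions: VO(acac)2 (5 mol %), t‑BuOOH, CH2Cl2, 0 °C → rt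
Reagents that add atoms: tert‑butyl hydroperoxide, CC(C)(C)OO
Why: Vanadium‑catalysed directed epoxidation: the homoallylic 6α‑OH delivers oxygen to the α face of the only alkene, setting C8 and C9; the remote tertiary 4‑OH cannot direct.

**Step 10**
Reactants: 11; 12, 4‑acetoxybenzoyl chloride
Product: 13, target
Conditions: 12, DMAP, Et3N, CH2Cl2, 0 °C → rt; then pyrrolidine, 0 °C (one pot)
Reagents that add atoms: 4‑acetoxybenzoyl chloride (12), CC(=O)Oc1ccc(cc1)C(Cl)=O (the acetyl is removed in the second stage)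
Why: DMAP‑catalysed acylation takes the secondary 6‑OH over the tertiary 4‑OH with retention, and pyrrolidine aminolyses only the aryl acetate; the hindered benzoate and the epoxide should survive.

## Compound list

1 | (S)‑(+)‑terpinen‑4‑ol | CC(C)[C@]1(O)CCC(C)=CC1 | starting material
2 | terpinen‑4‑ol TES ether | CC(C)[C@]1(O[Si](CC)(CC)CC)CCC(C)=CC1 | intermediate
3 | (3S)‑6‑oxo‑3‑isopropyl‑3‑(triethylsilyloxy)heptanal | CC(C)[C@](CC=O)(O[Si](CC)(CC)CC)CCC(C)=O | intermediate
4 | (5R)‑2‑methyl‑5‑isopropyl‑5‑(triethylsilyloxy)cyclopent‑1‑ene‑1‑carbaldehyde | CC(C)[C@]1(O[Si](CC)(CC)CC)CCC(C)=C1C=O | intermediate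
5 | 2‑methylbut‑3‑en‑1‑ol (racemic) | C=CC(C)CO | starting material
6 | 4‑bromo‑3‑methylbut‑1‑ene (racemic) | C=CC(C)CBr | intermediate
7 | 1‑[(5R)‑5‑hydroxy‑5‑isopropyl‑2‑methylcyclopent‑1‑enyl]‑3‑methylpent‑4‑en‑1‑ol (diastereomer mixture) | CC(C)[C@]1(O)CCC(C)=C1C(O)CC(C)C=C | intermediate
8 | 1‑[(5R)‑5‑hydroxy‑5‑isopropyl‑2‑methylcyclopent‑1‑enyl]‑3‑methylpent‑4‑en‑1‑one (C3 epimers) | CC(C)[C@]1(O)CCC(C)=C1C(=O)CC(C)C=C | intermediate
9 | 4β‑hydroxy‑5α‑H‑dauc‑8‑en‑6‑one | CC(C)[C@]1(O)CC[C@]2(C)CC=C(C)CC(=O)[C@H]21 | intermediate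
10 | (3R,3aS,4S,8aR)‑6,8a‑dimethyl‑3‑(propan‑2‑yl)‑1,2,3,3a,4,5,8,8a‑octahydroazulene‑3,4‑diol | CC(C)[C@]1(O)CC[C@]2(C)CC=C(C)C[C@H](O)[C@H]21 | intermediate
11 | 8α,9α‑epoxy diol | CC(C)[C@]1(O)CC[C@]2(C)C[C@@H]3O[C@]3(C)C[C@H](O)[C@H]21 | intermediate
12 | 4‑acetoxybenzoyl chloride | CC(=O)Oc1ccc(cc1)C(Cl)=O | starting material
13 | target | CC(C)[C@]1(O)CC[C@]2(C)C[C@@H]3O[C@]3(C)C[C@H](OC(=O)c3ccc(O)cc3)[C@H]21 | target

## Step count and risks

Total steps: 10. Longest linear sequence: 9 (Steps 1, 2, 3, 5, 6, 7, 8, 9, 10).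

Steps most likely to fail:

1. **Step 7 (proposed new cycloisomerisation).** Risks are slow 7‑endo attack at a tetrasubstituted β‑carbon, competing alkene isomerisation by back‑HAT, and the C1 facial selectivity, which rests on the hydrogen‑bond argument. Fallback with known chemistry and a different disconnection, from enal 4: allylMgBr 1,2‑addition; anionic oxy‑Cope (KH, 18‑crown‑6) to move the allyl group to C1; 2‑methylallylMgCl addition to the regenerated aldehyde; desilylation; Grubbs II ring‑closing metathesis to form C8=C9, rejoining the route at 10.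

2. **Step 3 (aldol condensation).** The nucleophilic carbon is neopentyl; the ketone‑enol mode (giving an acetylcyclopentene) or loss of silanol could compete. Fallback: a stepwise directed aldol instead of enamine condensation: selective silyl enol ether of the aldehyde, TiCl4 Mukaiyama aldol onto the ketone, then separate dehydration (MsCl/Et3N).

3. **Step 8 (directed reduction).** The β‑hydroxy ketone 9 can undergo retro‑aldol or dehydration, and delivery to the hindered C6 may be slow. Fallback: reduce with NaBH4/CeCl3 from the open α face to the 6β‑alcohol, install the ester with inversion by Mitsunobu reaction (4‑acetoxybenzoic acid, DIAD, PPh3), epoxidise with m‑CPBA relying on C1‑Me shielding of the β face, then cleave the aryl acetate.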